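(The data are calculated for an exercise, and the scatter is random.)

0.349 of the rest was isomer of the product B in the south-west run, where I counted as rest one minus target minus solid substrate, in fractions of the charge, summed over its readings; this isomer share of the rest is what I carried. Single readings gave from 0.282 at 60.0 min to 0.408 at 40.0 min, so it is a reading with scatter, and a steady share looks like a pre-equilibrium between isomer of the product B and the unseen species that fill the balance.

- south-west: solid substrate 0.15 M; run made earlier
- flask: solid substrate 0.10 M; time 5.0 h

south-west run (percent of the solid substrate charged)

| time / min | target / % | isomer of the product B / % | solid substrate / % |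
|---|---|---|---|
| 5.00 | 3.5 | 6.2 | 77.7 |
| 8.00 | 6.1 | 9.0 | 68.8 |
| 12.0 | 8.9 | 10.6 | 60.5 |
| 20.0 | 18.6 | 12.2 | 46.3 |
| 40.0 | 47.4 | 14.4 | 17.3 |
| 60.0 | 72.7 | 7.7 | 0 |

(each reading ± 1 percentage point)

- at the start none of the solid substrate is in solution
- what has only dissolved of solid substrate counts as not reacted
- a reading or a percentage of target counts all its forms, free or not
- the reaction counts as stopped when no species that holds the solid substrate changes by six tenths of a point or more over the second half of the time

- the state of affairs at 5.0 h: stopped, and by what, or still going (for what has run out or reacted, a solid counts together with what of it has only dissolved) (forward and back rates have come level / it is still moving / all of the solid substrate has reacted)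
- amount of target at 5.0 h, in percent of the solid substrate charged
- amount of isomer of the product B at 5.0 h, in percent of the solid substrate charged

Next I worked with the fraction not yet target. In the south-west run it fell from 52.6% at 40.0 min to 27.3% at 60.0 min, a half-life of 21.1 min. Taking the flask, charged at 0.10 M, as no slower, 5.0 h lay 11.4 such half-lives beyond that last reading, which left 0.0104% and put target at >99.9%.

The weak link was that half-life, read from two points and falling to zero by assumption. A steady share suggests steps running both ways, and such a rest may stop above zero, though the run showed no stop to measure. So I dropped that number and committed to a line: a high target, an end where forward and back rates come level, and isomer of the product B in the flask at 0.349 times one minus target.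

The forecast said all of the solid substrate has reacted, with target 96% (78% to 100%) and isomer of the product B 2% (0% to 8%), and kept open “a small equilibrium residue”; my line differs from it on the end, and on its target gives 1.40% of isomer.

The flask ended thus: forward and back rates have come level, with target 90.0% and isomer of the product B 3.44% at 5.0 h.

    starting material ⇌ target (K = 1.30, k = 0.0850 /min)
    target ⇌ isomer of the product A (K = 0.860, k = 0.0550 /min)
    isomer of the product A ⇌ isomer of the product B (K = 1.00, k = 0.210 /min)
    isomer of the product B ⇌ starting material (k = 0.410 /min)
    solid substrate ⇌ starting material, rate k5*(cs5 - [starting material]) while solid is left; crystals form when [starting material] > cs5 (solubility = 23.0 mM, k = 0.580 /min)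
    crystals ⇌ target, rate k6*(cs6 - [target]) while solid is left; crystals form when [target] > cs6 (solubility = 4.00 mM, k = 7.90 /min)

Target in the flask stood at 89.9% at 2.50 h and at 90.0% at 50.0 h. Taking 0.349 of the flask's rest of 10.00% gives 3.49% of isomer of the product B. In the neighbour flask charged with 0.25 M of solid substrate, target stood at 96.0% at 5.00 h; taking 0.349 of its rest of 4.00% gives 1.40%, and that flask held 1.38%.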